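## Structural features

48 is a Diels–Alder-type hetero-dimer of two sesquiterpene lactones. One half is a guaian-12,8-olide: a cyclopentene (C1–C5, C4=C5) fused along C1–C5 to a seven-membered ring (C1, C5–C10) that carries a trans-fused α-methylene-γ-lactone at C7/C8, a methyl group at C10 and an acetate at C2. The other half is a 1,10-seco-eudesman-12′,8′-olide: a tetrasubstituted cyclohexene (C5′=C10′) with a cis-fused γ-lactone at C7′/C8′, a free allylic hydroxyl at C6′ and the chain C4′(CH3)–C3′–C2′–C1′–OAc on C5′. The halves share the spiro carbon C11′: the bonds C1–C13′ and C3–C11′ make C1, C2, C3, C11′ and C13′ a cyclopentane, which with C4=C5 forms a bicyclo[2.2.1]heptene whose one-carbon bridge is C2. There are eleven stereocentres; ten form one continuous array C10–C1–C2–C3–C11′–C7′(–C6′)–C8′ together with C7–C8 across the seven-membered ring, two are quaternary (C1, C11′), and only C4′ is isolated. The fragile groups are the α-methylene lactone (Michael acceptor, sensitive to hydride, radicals and palladium hydrides), the two acetates (enolisable, base-labile) and the two tetrasubstituted alkenes (prone to migrate under acid). The real difficulty is the pair of neighbouring quaternary carbons: C1 belongs to three rings, and C11′ has the more crowded configuration, with C3 on the face of the primed lactone that also carries C6′ and with C7′ cis to C4 on the cyclopentane. The key step uses the fact that, without the C1–C5 bond, C1 to C10 form a ten-membered ring bridged between C1 and C3 by C13′–C11′; in it the C4=C5 and C1=C10 alkenes face each other, and C5 is separated from C1 by the three atoms C4, C3 and C2, all held on the preformed cyclopentane.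

## Logic of the disconnections

**48 back to 45.** The O–acetyl bonds at C2 and C1′ and the O–Si bond at C6′ are cut last. The two hydroxyls to be acetylated carry triethylsilyl groups and the one to stay free carries tert-butyldimethylsilyl, so 46 and 47 differ only by selective desilylation and acylation. The forward steps must leave the α-methylene lactone untouched.

**45 back to 42.** The C11=C13 bond is removed. With C11 as a plain methylene the lactone survives palladium and hydrogen-atom-transfer chemistry, and C11 is the only enolisable position because C11′ is quaternary and no acetate is yet present. The forward step is a single enolate methylenation. A lactone made by a methylene-forming ring closure and then saturated would carry a C13 methyl group, which the 13-nor series does not have, so the lactone is built unsubstituted at C11 from the start.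

**42 back to 41.** The C10–H bond is cut to an exocyclic C10=C14 alkene. The forward hydrogenation must touch only this 1,1-disubstituted alkene and must deliver hydrogen to the face of C10 that carries C13′.

**41 back to 40 (key).** The C1–C5 bond is cut. This opens both the cyclopentene and the seven-membered ring and leaves a bridged cyclodeca-1(10),4-diene with a C5 vinyl triflate. The quaternary C1 and two rings disappear in one operation. The forward step needs oxidative addition at C5 and carbopalladation of the tetrasubstituted C1=C10 alkene with C5 going to C1 and not to C10. The ring that forms contains C5, C4, C3, C2 and C1, so the connecting atoms are C4, C3 and C2.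

**40 back to 37.** The C5–O(triflate) bond is traced to the α-methylene ketone 39, whose conjugate reduction gives the C4=C5 enolate regiospecifically; deprotonation of a C5 ketone would go to C6. The C4–C5 bond is then cut (38) to a C4 vinyl triflate and a C5 aldehyde in 37. This ring closure creates no lasting stereocentre, because C7 and C8 are already fixed in a preformed lactone. The forward demand is a medium-ring Nozaki–Hiyama–Kishi closure and an enolate geometry with oxygen cis to C3.

**37 back to 32.** Only functional groups change: the C5 aldehyde comes from the vinyl group on C7 (36, 35), the C4 enol triflate from a methyl ketone (34) and this from a protected carbinol (33, 32). The forward steps need orthogonality of p-methoxybenzyl against silyl ethers and kinetic enolisation at the methyl group.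

**32 back to 28.** The C1–C2 and C10–C14 bonds are cut together: the cyclopentanol 29 with its tetrasubstituted exocyclic alkene is the product of an alkylative cyclisation of the ynal 28. The syn addition fixes C9 cis to C13′, which a carbonyl olefination of a cyclopentanone could not guarantee. The C2 carbinol is adjusted by oxidation and reduction (30, 31).

**28 back to 25 and 24, and 25 back to 18.** The C11′–C13′ bond is cut (26 to 25 + 24), then the C3–C2 bond (25 to 18). The order matters: the group that enters C11′ last is expected on the open face syn to H7′. This is where C13′ must be, whereas an annulation onto a preformed α-methylene lactone would place C3 there and give the C11′ epimer. C3 is therefore attached first (conjugate addition to the alkylidene lactone 18) and C13′ last (enolate alkylation). The demand is facial control at C3 and C11′ by the cis-fused lactone.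

**18 back to 14 and 15.** The C11′=C3 bond is cut by aldol condensation. 15 supplies C3, C4 and C15, and its alkoxy stereocentre helps to steer the conjugate addition before it is oxidised away.

**14 back to 1, 2 and 4.** The C5′=C10′ alkene is cut by ring-closing metathesis (11 to 10), the lactone C–O bond and C8′–C9′ by allylboration (10 to 8), and C6′–C7′ by an auxiliary-controlled syn-aldol (6 to 3 + 5). 3 comes from 1 and 2, and 5 from 4, which brings C4′ from the chiral pool. The hard demand is the metathesis to a tetrasubstituted alkene.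

**24 back to 19.** The C9–C10 bond is cut (acetylide on a primary triflate) and the C7–C6 bond (conjugate addition anti to the C8 substituent). C8 comes from 19, and C7 is set relative to it.

## Other disconnections considered

**Alternative 1:** The cut is C6′–C7′ of the cyclohexene, with the lactone alkene moved from C7′=C11′ to C11′=C13′.
- Forward step: zinc inserts into the allylic C–Br bond of the bromomethyl-butenolide enal A1; the allylzinc attacks the aldehyde through C7′ (Barbier-type γ-allylation) and gives the monomer A2.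
- In its favour: one step makes the ring, the C6′ carbinol and the methylene lactone. Cis ring fusion is inherent because the lactone ring already exists. Both fragments come from the chiral pool.
- Against it here: it ends at the complete methylene lactone A2, so C13′ is already on C11′ and C3 would have to be attached last, on the face expected to be hindered. The union with the other half would be a late intermolecular [4+2] addition with open regio-, endo/exo- and facial selectivity. A1 also needs a tetrasubstituted enal of defined geometry.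
- Comparison: on step economy for the primed half the alternative is the better (one closure against steps 3–9 here). On stereocontrol at C6′ it is at best the equal (Barbier closure against an auxiliary-controlled aldol). On the C11′ configuration and on the union of the halves the chosen plan is the more controlled.

**Alternative 2:** The cut is the C1–C2 bond, made by a 1,2-shift.
- Forward step: BF3·OEt2 opens the epoxide A3 at the allylic C1; C2 migrates from the other epoxide carbon to C1, and that carbon becomes the aldehyde C13′ of A4, contracting a six-membered ring to the cyclopentene.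
- In its favour: the quaternary C1 is formed stereospecifically (migration anti to the breaking C–O bond). On predictability of the C1 configuration this is the equal or the better of a transannular Heck reaction. C13′ arrives as a usable aldehyde, and the seven-membered ring and its lactone come from established guaianolide chemistry.
- Against it here: the spiro carbon C11′ is still missing. Two bonds to it (C13′–C11′ at a neopentyl aldehyde and C3–C11′ at a carbon that still bears oxygen) have to be made afterwards, with the same facial problem at C11′. The allylic cation may lose a proton or undergo a hydride shift instead of the ring contraction.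
- Comparison: the mechanism is cationic and needs no metal. Structurally it builds the cyclopentene by contraction rather than by closing two rings at once, and the sequence would be more linear and probably longer.

**Alternative 3:** The cut is C11–C12 and C12–O8 of the guaianolide lactone.
- Forward step: zerovalent palladium adds to the vinyl triflate A5, CO inserts, and the acylpalladium is captured by the trans C8 hydroxyl to give A6, which is identical with 47.
- In its favour: the sensitive α-methylene lactone appears in one step at the very end and never meets Heck or radical conditions. The acetates can already be in place, so the end game is shorter than steps 33–35 here; on this point the alternative is the better.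
- Against it here: it is an end-game tactic and does not say how C1–C5 is made. A5 needs a C7 acetyl group (epimerisable, and an extra enolisable ketone) and a free trans C8 hydroxyl carried through the whole assembly. The kinetic enol triflate would have to be formed beside two acetates. The lactone could no longer bring C7 and C8 from the chiral pool.
- Comparison: mechanistically it is as well founded as the enolate methylenation. It could replace the last steps of the chosen plan, at the cost of the preformed lactone that fixes C7/C8 and makes the medium-ring closure stereochemically silent.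

Key step: step 31

Assumption 1: 15 and 19 are taken as purchasable single enantiomers (15 is otherwise two steps from methyl (R)-lactate).
Assumption 2: atom labels follow guaiane numbering (C1–C15) for the half that contains C1 and primed seco-eudesmane numbering for the other half.

## Route

Step 1
Reactants: 1 (S)-4-benzyl-1,3-thiazolidine-2-thione; 2 methyl 4-chloro-4-oxobutanoate
Product: 3 methyl 4-[(4S)-4-benzyl-2-thioxo-1,3-thiazolidin-3-yl]-4-oxobutanoate
Conditions: Et3N, DMAP (cat.), CH2Cl2, 0 °C to rt
Reagents that add atoms: none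
Why: N-acylation of the thiazolidinethione by an acid chloride; it places the auxiliary on the four-carbon unit that becomes C8′, C7′, C11′ and C12′.

Step 2
Reactants: 4 (S)-citronellal
Product: 5 (3S)-3,7-dimethyl-2-methylideneoct-6-enal
Conditions: aq. HCHO, pyrrolidine (10 mol %), EtCO2H (10 mol %), i-PrOH, 45 °C
Reagents that add atoms: formaldehyde, C=O
Why: Organocatalytic α-methylenation of an aldehyde (Mannich condensation, then loss of the amine); C4′ is β to the carbonyl and is not touched.

Step 3
Reactants: 3 N-acylthiazolidinethione; 5 enal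
Product: 6 syn-aldol adduct, methyl (3S,4S,6S)-3-[(4S)-4-benzyl-2-thioxo-1,3-thiazolidine-3-carbonyl]-4-hydroxy-6,10-dimethyl-5-methylideneundec-9-enoate
Conditions: TiCl4, i-Pr2NEt, N-methylpyrrolidinone (1 equiv each), CH2Cl2, 0 °C; then 5, −78 to 0 °C
Reagents that add atoms: none
Why: Titanium-mediated syn-aldol of an N-acylthiazolidinethione: the Z-enolate adds through a chair transition state on the face away from the benzyl group, which should set C7′ and C6′ syn with auxiliary control; the enal should react 1,2 and the low temperature limits Lewis-acid ene reaction of the remote alkene.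

Step 4
Reactants: 6 aldol adduct
Product: 7 C6′ tert-butyldimethylsilyl ether of 6
Conditions: TBSOTf, 2,6-lutidine, CH2Cl2, −78 to 0 °C
Reagents that add atoms: tert-butyldimethylsilyl triflate, CC(C)(C)[Si](C)(C)OS(=O)(=O)C(F)(F)F
Why: Silylation of a hindered secondary alcohol with a silyl triflate and a non-nucleophilic base; this group stays to the last step.

Step 5
Reactants: 7 silylated aldol adduct
Product: 8 aldehyde, methyl (3S,4S,6S)-4-[(tert-butyldimethylsilyl)oxy]-3-formyl-6,10-dimethyl-5-methylideneundec-9-enoate
Conditions: i-Bu2AlH, CH2Cl2, −78 °C; Rochelle salt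
Reagents that add atoms: none
Why: N-Acylthiazolidinethiones are reduced directly to aldehydes by i-Bu2AlH at low temperature, faster than a methyl ester; the auxiliary is released and 8 is used at once to avoid epimerisation at C7′.

Step 6
Reactants: 8 aldehyde
Product: 10 cis-lactone diene, (4R,5R)-4-{(1S,3S)-1-[(tert-butyldimethylsilyl)oxy]-3,7-dimethyl-2-methylideneoct-6-en-1-yl}-5-(2-methylprop-2-en-1-yl)oxolan-2-one, via hydroxy ester 9 (not isolated)
Conditions: 2-methylallyl-B(pin), (R)-TRIP (5 mol %), PhMe, −30 °C; then PPTS (cat.), CH2Cl2, rt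
Reagents that add atoms: 2-(2-methylallyl)-4,4,5,5-tetramethyl-1,3,2-dioxaborolane, CC(=C)CB1OC(C)(C)C(C)(C)O1
Why: Chiral-phosphoric-acid-catalysed allylboration through a closed six-membered transition state; the (R)-catalyst should direct the allyl group to the Re face of the aldehyde and so set C8′ under catalyst control, and the γ-hydroxy ester then lactonises with retention to the 4,5-cis lactone.

Step 7
Reactants: 10 lactone diene
Product: 11 cis-fused bicyclic nor-lactone (C5′=C10′ tetrasubstituted, C6′–OTBS, prenyl-terminated side chain)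
Conditions: RuCl2(SIMes)(=CH-C6H4-2-O-i-Pr) (second-generation Hoveyda–Grubbs catalyst, 10 mol %), PhMe, 100 °C, argon sparge
Reagents that add atoms: none
Why: Ring-closing metathesis of two 1,1-disubstituted alkenes to a tetrasubstituted cyclohexene; the cis lactone holds the two alkenes together and the trisubstituted side-chain alkene should react far more slowly.

Step 8
Reactants: 11 bicyclic lactone
Product: 13 primary alcohol at C1′, via aldehyde 12 (not isolated)
Conditions: OsO4 (2 mol %), NaIO4, 2,6-lutidine, dioxane/H2O, rt; then NaBH4, MeOH, 0 °C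
Reagents that add atoms: sodium periodate (oxygen donor through OsO4), [Na+].[O-][I](=O)(=O)=O; osmium tetroxide, O=[Os](=O)(=O)=O
Why: Lemieux–Johnson cleavage of the only trisubstituted alkene (the hindered tetrasubstituted ring alkene should be much slower), then borohydride reduction of the aldehyde in the presence of the lactone.

Step 9
Reactants: 13 alcohol
Product: 14 nor-lactone with C1′–OTES and C6′–OTBS (C11′ = CH2)
Conditions: TESCl, imidazole, CH2Cl2, 0 °C
Reagents that add atoms: chlorotriethylsilane, CC[Si](Cl)(CC)CC
Why: Silylation of a primary alcohol; the triethylsilyl group marks the oxygen that is acetylated at the end.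

Step 10
Reactants: 14 nor-lactone; 15 (R)-2-[(4-methoxybenzyl)oxy]propanal
Product: 18 (E)-alkylidene lactone (C11′=C3, C4 bearing OPMB and CH3), via aldol adduct 16 (not isolated), via mesylate 17 (not isolated)
Conditions: LiN(i-Pr)2, THF, −78 °C; 15; MeSO2Cl, −78 to 0 °C; DBU, rt
Reagents that add atoms: none
Why: Aldol addition of the lactone enolate, mesylation of the aldolate and E1cB elimination; the elimination should give the more stable E isomer (C4 cis to C7′), and the alkoxy stereocentre of 15 is not involved.

Step 11
Reactants: 19 (R)-5-(hydroxymethyl)furan-2(5H)-one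
Product: 20 (R)-5-{[(tert-butyldimethylsilyl)oxy]methyl}furan-2(5H)-one
Conditions: TBSCl, imidazole, CH2Cl2, rt
Reagents that add atoms: tert-butyldimethylsilyl chloride, CC(C)(C)[Si](C)(C)Cl
Why: Silylation of the primary alcohol so that the butenolide can take an organocopper reagent.

Step 12
Reactants: 20 silyloxymethyl butenolide
Product: 21 (4S,5R)-5-{[(tert-butyldimethylsilyl)oxy]methyl}-4-vinyloxolan-2-one (trans)
Conditions: CH2=CHMgBr, CuBr·SMe2 (10 mol %), THF, −78 °C; aq. NH4Cl
Reagents that add atoms: vinylmagnesium bromide, C=C[Mg]Br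
Why: Copper-catalysed conjugate addition to a γ-substituted butenolide; it takes place anti to the C8 substituent, so C7 is set trans to C8 as in the trans-lactone of 48.

Step 13
Reactants: 21 silyl ether
Product: 22 (4S,5R)-5-(hydroxymethyl)-4-vinyloxolan-2-one
Conditions: HF·pyridine, THF, 0 °C to rt
Reagents that add atoms: none
Why: Fluoride cleavage of the primary silyl ether; the γ-lactone is the stable ring size and should not translactonise.

Step 14
Reactants: 22 hydroxymethyl lactone
Product: 24 (4S,5S)-5-(4-chlorobut-2-yn-1-yl)-4-vinyloxolan-2-one, via triflate 23 (not isolated)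
Conditions: Tf2O, 2,6-lutidine, CH2Cl2, −78 °C; then LiC≡CCH2Cl (from propargyl chloride and n-BuLi), THF/DMPU, −78 to −40 °C
Reagents that add atoms: propargyl chloride, C#CCCl
Why: SN2 displacement of a primary triflate by a lithium acetylide at low temperature, which should be faster than addition to the lactone; it forms C9–C10 and brings the propargylic chloride for the later alkylation.

Step 15
Reactants: 18 alkylidene lactone
Product: 25 conjugate adduct (C3 bearing CH2SiMe2(O-i-Pr) and the C4 side chain; C11′–H, epimers)
Conditions: (i-PrO)Me2SiCH2MgCl, CuBr·SMe2 (20 mol %), THF, −78 to −30 °C; aq. NH4Cl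
Reagents that add atoms: [(isopropoxydimethylsilyl)methyl]magnesium chloride, CC(C)O[Si](C)(C)C[Mg]Cl
Why: Copper-catalysed conjugate addition of a masked hydroxymethyl Grignard reagent; the nucleophile should add to C3 on the lactone face syn to H7′ (the other face is covered by C6′ and its silyloxy group), which is also anti to the C4 alkoxy group when the C4 hydrogen points towards C7′, so both controls are matched and set C3.

Step 16
Reactants: 25 conjugate adduct; 24 propargylic chloride
Product: 26 α-propargylated lactone with quaternary C11′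
Conditions: LiN(i-Pr)2, THF/HMPA, −78 °C; 24, n-Bu4NI (cat.), −78 to −20 °C
Reagents that add atoms: none
Why: C-Alkylation of a lactone enolate by a propargylic halide; the electrophile should enter on the face syn to H7′, away from C6′ and anti to the larger C3 substituent, so C13′ ends cis to H7′ and C3 on the C6′ side as in 48.

Step 17
Reactants: 26 alkoxysilane
Product: 27 primary alcohol (C2 = CH2OH)
Conditions: H2O2, KHCO3, THF/MeOH, 40 °C
Reagents that add atoms: hydrogen peroxide, OO
Why: Tamao oxidation of the alkoxysilane C–Si bond to C–OH; fluoride-free conditions spare the silyl ethers.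

Step 18
Reactants: 27 alcohol
Product: 28 ynal (C2 = CHO)
Conditions: Dess–Martin periodinane, NaHCO3, CH2Cl2, 0 °C
Reagents that add atoms: none
Why: Buffered Dess–Martin oxidation of a primary alcohol; the aldehyde is used at once to protect the C3 stereocentre.

Step 19
Reactants: 28 ynal
Product: 29 cyclopentanol with exocyclic C1=C10 alkene (C9 cis to C13′; C2 epimers)
Conditions: Ni(cod)2 (10 mol %), Me2Zn, THF, 0 °C
Reagents that add atoms: dimethylzinc, C[Zn]C
Why: Nickel-catalysed alkylative cyclisation of an ynal: zerovalent nickel couples the aldehyde and the proximal alkyne carbon to an oxanickelacycle (C1–C2 bond), and methyl transfer from zinc with reductive elimination puts CH3 on C10 cis to C2, so C9 is cis to C13′; the C2 configuration is irrelevant here.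

Step 20
Reactants: 29 allylic alcohol
Product: 30 enone (C2 ketone)
Conditions: Dess–Martin periodinane, NaHCO3, CH2Cl2, rt
Reagents that add atoms: none
Why: Oxidation of the secondary allylic alcohol; it removes the uncontrolled C2 centre.

Step 21
Reactants: 30 enone
Product: 31 allylic alcohol (C2–OH cis to the C4 side chain)
Conditions: NaBH4, CeCl3·7H2O, MeOH, −78 °C
Reagents that add atoms: none
Why: Luche 1,2-reduction; hydride should reach C2 on the face away from the C3 side chain, so the hydroxyl ends cis to C4 as in 48.

Step 22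
Reactants: 31 alcohol
Product: 32 C2 triethylsilyl ether
Conditions: TESOTf, 2,6-lutidine, CH2Cl2, −78 °C
Reagents that add atoms: triethylsilyl triflate, CC[Si](CC)(CC)OS(=O)(=O)C(F)(F)F
Why: Silylation of a hindered secondary alcohol; triethylsilyl marks the second oxygen to be acetylated.

Step 23
Reactants: 32 p-methoxybenzyl ether
Product: 33 C4 alcohol
Conditions: DDQ, CH2Cl2/pH 7 buffer, 0 °C
Reagents that add atoms: none
Why: Oxidative cleavage of the p-methoxybenzyl ether, orthogonal to the three silyl ethers and to the alkenes at low temperature.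

Step 24
Reactants: 33 alcohol
Product: 34 C4 methyl ketone
Conditions: Dess–Martin periodinane, NaHCO3, CH2Cl2, rt
Reagents that add atoms: none
Why: Oxidation of the secondary alcohol; the temporary C4 centre disappears.

Step 25
Reactants: 34 methyl ketone
Product: 35 enol triflate C4(OTf)=C15H2
Conditions: KN(SiMe3)2, THF, −78 °C; PhNTf2
Reagents that add atoms: N-phenylbis(trifluoromethanesulfonimide), O=S(=O)(N(c1ccccc1)S(=O)(=O)C(F)(F)F)C(F)(F)F
Why: Kinetic deprotonation of the methyl ketone at CH3 and O-triflation; the hindered C3–H and the less acidic lactone α-hydrogens should not compete at −78 °C.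

Step 26
Reactants: 35 enol triflate with C7 vinyl group
Product: 36 primary alcohol at C5
Conditions: 9-BBN, THF, 0 °C to rt; then H2O2, pH 7 phosphate buffer
Reagents that add atoms: hydrogen peroxide, OO
Why: 9-BBN hydroborates the monosubstituted alkene in preference to the enol triflate and the tetrasubstituted alkenes; buffered oxidation spares lactones and triflate.

Step 27
Reactants: 36 alcohol
Product: 37 C5 aldehyde
Conditions: Dess–Martin periodinane, NaHCO3, CH2Cl2, 0 °C
Reagents that add atoms: none
Why: Mild oxidation of the primary alcohol to the aldehyde for ring closure.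

Step 28
Reactants: 37 vinyl triflate aldehyde
Product: 38 bridged ten-membered allylic alcohol (C4=C15H2 exocyclic, C5–OH epimers)
Conditions: CrCl2 (10 equiv), NiCl2 (1 mol %), DMSO/THF, rt, 0.002 M, slow addition
Reagents that add atoms: none
Why: Nozaki–Hiyama–Kishi macrocyclisation: zerovalent nickel inserts into the C–OTf bond, the vinyl group passes to trivalent chromium and adds 1,2 to the aldehyde; the C4–C5 bond closes the ten-membered ring without a lasting stereocentre, since C5 is oxidised next.

Step 29
Reactants: 38 allylic alcohol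
Product: 39 bridged ten-membered α-methylene ketone
Conditions: Dess–Martin periodinane, NaHCO3, CH2Cl2, rt
Reagents that add atoms: none
Why: Oxidation of the allylic alcohol to the enone that allows regiospecific enolate formation.

Step 30
Reactants: 39 α-methylene ketone
Product: 40 bridged ten-membered C5 vinyl triflate (C3 and triflate oxygen cis on C4=C5)
Conditions: LiBH(s-Bu)3, THF, −78 °C; then N-(5-chloro-2-pyridyl)bis(trifluoromethanesulfonimide), −78 to 0 °C
Reagents that add atoms: Comins' reagent, O=S(=O)(N(c1ccc(Cl)cn1)S(=O)(=O)C(F)(F)F)C(F)(F)F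
Why: Conjugate hydride addition to the exocyclic methylene gives only the C4=C5 enolate, which is O-triflated; reaction through the s-trans enone (C=O anti to C=CH2, C3 and C6 antiperiplanar in the ring) should give the isomer with oxygen cis to C3.

Step 31
Reactants: 40 bridged ten-membered C5 vinyl triflate
Product: 41 silyl-protected 13-nor dimer with C10 exocyclic methylene
Conditions: Pd(OAc)2 (15 mol %), PPh3 (45 mol %), Et3N, MeCN, 75 °C
Reagents that add atoms: none
Why: Pd(OAc)2 (divalent palladium) is reduced in situ to zerovalent palladium, which inserts into the C5–O triflate bond with retention of alkene geometry; the vinylpalladium then adds syn across the tetrasubstituted C1=C10 alkene, C5 to C1 and palladium to C10, and the tertiary alkylpalladium loses a β-hydrogen from C14 to give the exocyclic methylene (loss from C9 would give the endocyclic isomer, which the next step also reduces to 42). The closest known reaction type is the intramolecular Heck cyclisation of vinyl triflates that forms quaternary carbons, here in a transannular setting. The cyclopentene (C1–C5) closes in the 5-exo-trig mode through the connecting atoms C4, C3 and C2, and the same bond closes the seven-membered ring (C1, C5–C10) in a 7-endo-trig sense by dividing the ten-membered ring. The one new stereocentre, C1, is controlled by C3: C4 and C1 are 1,3-related on the preformed cyclopentane, so the C4=C5 bridge can only span them cis. The step needs regioselectivity for C1 over C10 (the competing 6-exo closure through C6–C9 to a six-membered ring), which should be secured because C5 is held over C1 by the rigid cyclopentane, and by the Z relation of C3 and palladium on C4=C5. The nor-lactone, the silyl ethers and the other tetrasubstituted alkene have no group that palladium can engage.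

Step 32
Reactants: 41 exocyclic alkene
Product: 42 C10 β-methyl 13-nor dimer
Conditions: Mn(dpm)3 (10 mol %), PhSiH3, t-BuOOH, i-PrOH, rt
Reagents that add atoms: none
Why: Mukaiyama-type hydrogen-atom-transfer hydrogenation: a manganese hydride (from trivalent Mn(dpm)3) gives a hydrogen atom to C14, and the tertiary C10 radical should take its hydrogen on the less hindered face next to C13′, away from the C2 silyloxy bridge, which sets the C10 methyl as in 48; tetrasubstituted alkenes are inert.

Step 33
Reactants: 42 nor-lactone
Product: 45 silyl-protected α-methylene lactone, via Mannich base 43 (not isolated), via ammonium iodide 44 (not isolated)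
Conditions: LiN(SiMe3)2, THF, −78 °C; CH2=NMe2+ I−, −78 to 0 °C; then MeI, rt; then DBU, 0 °C
Reagents that add atoms: Eschenmoser's salt, C=[N+](C)C.[I-]
Why: Eschenmoser methylenation: Mannich reaction of the lactone enolate, N-methylation and base-induced elimination; C11 is the only enolisable position because C11′ is quaternary and no acetate is present.

Step 34
Reactants: 45 tris-silyl ether
Product: 46 C2, C1′ diol with C6′–OTBS
Conditions: HF·pyridine, pyridine, THF, 0 °C
Reagents that add atoms: none
Why: Buffered fluoride removes the two triethylsilyl ethers much faster than the hindered secondary tert-butyldimethylsilyl ether.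

Step 35
Reactants: 46 diol
Product: 47 C2, C1′ diacetate with C6′–OTBS
Conditions: Ac2O, pyridine, DMAP, CH2Cl2, rt
Reagents that add atoms: acetic anhydride, CC(=O)OC(C)=O
Why: DMAP-catalysed acetylation of the primary and the hindered secondary alcohol; C6′ stays protected.

Step 36
Reactants: 47 silyl ether
Product: 48 target CNP0211028.3
Conditions: HF·pyridine, THF, rt
Reagents that add atoms: none
Why: Fluoride cleavage of the last silyl ether under conditions that spare acetates and the α-methylene lactone.

## Compound list

1 | (S)-4-benzyl-1,3-thiazolidine-2-thione | S=C1N[C@@H](Cc2ccccc2)CS1 | starting material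
2 | methyl 4-chloro-4-oxobutanoate | COC(=O)CCC(Cl)=O | starting material
3 | methyl 4-[(4S)-4-benzyl-2-thioxo-1,3-thiazolidin-3-yl]-4-oxobutanoate | COC(=O)CCC(=O)N1[C@@H](Cc2ccccc2)CSC1=S | intermediate
4 | (S)-citronellal | O=CC[C@@H](C)CCC=C(C)C | starting material
5 | (3S)-3,7-dimethyl-2-methylideneoct-6-enal | O=CC(=C)[C@@H](C)CCC=C(C)C | intermediate
6 | syn-aldol adduct, methyl (3S,4S,6S)-3-[(4S)-4-benzyl-2-thioxo-1,3-thiazolidine-3-carbonyl]-4-hydroxy-6,10-dimethyl-5-methylideneundec-9-enoate | COC(=O)C[C@H](C(=O)N1[C@@H](Cc2ccccc2)CSC1=S)[C@H](O)C(=C)[C@@H](C)CCC=C(C)C | intermediate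
7 | C6′ tert-butyldimethylsilyl ether of 6 | COC(=O)C[C@H](C(=O)N1[C@@H](Cc2ccccc2)CSC1=S)[C@H](O[Si](C)(C)C(C)(C)C)C(=C)[C@@H](C)CCC=C(C)C | intermediate
8 | methyl (3S,4S,6S)-4-[(tert-butyldimethylsilyl)oxy]-3-formyl-6,10-dimethyl-5-methylideneundec-9-enoate | COC(=O)C[C@H](C=O)[C@H](O[Si](C)(C)C(C)(C)C)C(=C)[C@@H](C)CCC=C(C)C | intermediate
9 | hydroxy ester from allylboration of 8 (C8′ carbinol with 2-methylallyl group) | COC(=O)C[C@H]([C@H](O)CC(C)=C)[C@H](O[Si](C)(C)C(C)(C)C)C(=C)[C@@H](C)CCC=C(C)C | intermediate (not isolated)
10 | (4R,5R)-4-{(1S,3S)-1-[(tert-butyldimethylsilyl)oxy]-3,7-dimethyl-2-methylideneoct-6-en-1-yl}-5-(2-methylprop-2-en-1-yl)oxolan-2-one | C1C(=O)O[C@H](CC(C)=C)[C@@H]1[C@H](O[Si](C)(C)C(C)(C)C)C(=C)[C@@H](C)CCC=C(C)C | intermediate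
11 | cis-fused 13′-nor-seco-eudesm-5′(10′)-en-12′,8′-olide, C6′–OTBS, side chain ending in the prenyl alkene | C1C(=O)O[C@@H]2CC(C)=C([C@@H](C)CCC=C(C)C)[C@@H](O[Si](C)(C)C(C)(C)C)[C@@H]21 | intermediate
12 | side-chain aldehyde (C1′ = CHO) from 11 | C1C(=O)O[C@@H]2CC(C)=C([C@@H](C)CCC=O)[C@@H](O[Si](C)(C)C(C)(C)C)[C@@H]21 | intermediate (not isolated)
13 | C1′ primary alcohol, C6′–OTBS nor-lactone | C1C(=O)O[C@@H]2CC(C)=C([C@@H](C)CCCO)[C@@H](O[Si](C)(C)C(C)(C)C)[C@@H]21 | intermediate
14 | nor-lactone with C1′–OTES and C6′–OTBS (C11′ = CH2) | C1C(=O)O[C@@H]2CC(C)=C([C@@H](C)CCCO[Si](CC)(CC)CC)[C@@H](O[Si](C)(C)C(C)(C)C)[C@@H]21 | intermediate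
15 | (R)-2-[(4-methoxybenzyl)oxy]propanal | C[C@@H](OCc1ccc(OC)cc1)C=O | starting material
16 | aldol adduct of 14 and 15 (C3 carbinol, C11′–H) | C[C@@H](OCc3ccc(OC)cc3)C(O)C1C(=O)O[C@@H]2CC(C)=C([C@@H](C)CCCO[Si](CC)(CC)CC)[C@@H](O[Si](C)(C)C(C)(C)C)[C@@H]21 | intermediate (not isolated)
17 | C3 mesylate of 16 | C[C@@H](OCc3ccc(OC)cc3)C(OS(C)(=O)=O)C1C(=O)O[C@@H]2CC(C)=C([C@@H](C)CCCO[Si](CC)(CC)CC)[C@@H](O[Si](C)(C)C(C)(C)C)[C@@H]21 | intermediate (not isolated)
18 | (E)-alkylidene lactone, C11′=C3, C4 (R) bearing OPMB and CH3 | C[C@@H](OCc3ccc(OC)cc3)/C=C1/C(=O)O[C@@H]2CC(C)=C([C@@H](C)CCCO[Si](CC)(CC)CC)[C@@H](O[Si](C)(C)C(C)(C)C)[C@@H]21 | intermediate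
19 | (R)-5-(hydroxymethyl)furan-2(5H)-one | OC[C@@H]1OC(=O)C=C1 | starting material
20 | (R)-5-{[(tert-butyldimethylsilyl)oxy]methyl}furan-2(5H)-one | O=C1C=C[C@H](CO[Si](C)(C)C(C)(C)C)O1 | intermediate
21 | (4S,5R)-5-{[(tert-butyldimethylsilyl)oxy]methyl}-4-vinyloxolan-2-one | O=C1C[C@@H](C=C)[C@H](CO[Si](C)(C)C(C)(C)C)O1 | intermediate
22 | (4S,5R)-5-(hydroxymethyl)-4-vinyloxolan-2-one | O=C1C[C@@H](C=C)[C@H](CO)O1 | intermediate
23 | primary triflate of 22 | O=C1C[C@@H](C=C)[C@H](COS(=O)(=O)C(F)(F)F)O1 | intermediate (not isolated)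
24 | (4S,5S)-5-(4-chlorobut-2-yn-1-yl)-4-vinyloxolan-2-one | O=C1C[C@@H](C=C)[C@H](CC#CCCl)O1 | intermediate
25 | conjugate adduct: C3 bearing CH2SiMe2(O-i-Pr) and CH(OPMB)CH3, C11′–H (epimers) | C[C@@H](OCc3ccc(OC)cc3)[C@@H](C[Si](C)(C)OC(C)C)C1C(=O)O[C@@H]2CC(C)=C([C@@H](C)CCCO[Si](CC)(CC)CC)[C@@H](O[Si](C)(C)C(C)(C)C)[C@@H]21 | intermediate
26 | α-propargylated lactone with quaternary C11′ (C13′–C1≡C10–C9 link to the trans-lactone) | O=C1C[C@@H](C=C)[C@H](CC#CC[C@]2(C(=O)O[C@@H]3CC(C)=C([C@@H](C)CCCO[Si](CC)(CC)CC)[C@@H](O[Si](C)(C)C(C)(C)C)[C@@H]32)[C@H](C[Si](C)(C)OC(C)C)[C@@H](C)OCc4ccc(OC)cc4)O1 | intermediate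
27 | primary alcohol (C2 = CH2OH) | O=C1C[C@@H](C=C)[C@H](CC#CC[C@]2(C(=O)O[C@@H]3CC(C)=C([C@@H](C)CCCO[Si](CC)(CC)CC)[C@@H](O[Si](C)(C)C(C)(C)C)[C@@H]32)[C@H](CO)[C@@H](C)OCc4ccc(OC)cc4)O1 | intermediate
28 | ynal (C2 = CHO) | O=C1C[C@@H](C=C)[C@H](CC#CC[C@]2(C(=O)O[C@@H]3CC(C)=C([C@@H](C)CCCO[Si](CC)(CC)CC)[C@@H](O[Si](C)(C)C(C)(C)C)[C@@H]32)[C@H](C=O)[C@@H](C)OCc4ccc(OC)cc4)O1 | intermediate
29 | spiro-lactone cyclopentanol with exocyclic C1=C10 alkene (C9 cis to C13′), C2–OH epimers | O=C1C[C@@H](C=C)[C@H](C/C(C)=C2\C[C@]3(C(=O)O[C@@H]4CC(C)=C([C@@H](C)CCCO[Si](CC)(CC)CC)[C@@H](O[Si](C)(C)C(C)(C)C)[C@@H]43)[C@@H]([C@@H](C)OCc5ccc(OC)cc5)C2O)O1 | intermediate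
30 | C2 ketone (alkylidene cyclopentanone) | O=C1C[C@@H](C=C)[C@H](C/C(C)=C2\C[C@]3(C(=O)O[C@@H]4CC(C)=C([C@@H](C)CCCO[Si](CC)(CC)CC)[C@@H](O[Si](C)(C)C(C)(C)C)[C@@H]43)[C@@H]([C@@H](C)OCc5ccc(OC)cc5)C2=O)O1 | intermediate
31 | C2 alcohol, hydroxyl cis to the C4 side chain | O=C1C[C@@H](C=C)[C@H](C/C(C)=C2\C[C@]3(C(=O)O[C@@H]4CC(C)=C([C@@H](C)CCCO[Si](CC)(CC)CC)[C@@H](O[Si](C)(C)C(C)(C)C)[C@@H]43)[C@@H]([C@@H](C)OCc5ccc(OC)cc5)[C@H]2O)O1 | intermediate
32 | C2 triethylsilyl ether | O=C1C[C@@H](C=C)[C@H](C/C(C)=C2\C[C@]3(C(=O)O[C@@H]4CC(C)=C([C@@H](C)CCCO[Si](CC)(CC)CC)[C@@H](O[Si](C)(C)C(C)(C)C)[C@@H]43)[C@@H]([C@@H](C)OCc5ccc(OC)cc5)[C@H]2O[Si](CC)(CC)CC)O1 | intermediate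
33 | C4 secondary alcohol | O=C1C[C@@H](C=C)[C@H](C/C(C)=C2\C[C@]3(C(=O)O[C@@H]4CC(C)=C([C@@H](C)CCCO[Si](CC)(CC)CC)[C@@H](O[Si](C)(C)C(C)(C)C)[C@@H]43)[C@@H]([C@@H](C)O)[C@H]2O[Si](CC)(CC)CC)O1 | intermediate
34 | C4 methyl ketone | O=C1C[C@@H](C=C)[C@H](C/C(C)=C2\C[C@]3(C(=O)O[C@@H]4CC(C)=C([C@@H](C)CCCO[Si](CC)(CC)CC)[C@@H](O[Si](C)(C)C(C)(C)C)[C@@H]43)[C@@H](C(C)=O)[C@H]2O[Si](CC)(CC)CC)O1 | intermediate
35 | enol triflate C4(OTf)=C15H2 | O=C1C[C@@H](C=C)[C@H](C/C(C)=C2\C[C@]3(C(=O)O[C@@H]4CC(C)=C([C@@H](C)CCCO[Si](CC)(CC)CC)[C@@H](O[Si](C)(C)C(C)(C)C)[C@@H]43)[C@@H](C(=C)OS(=O)(=O)C(F)(F)F)[C@H]2O[Si](CC)(CC)CC)O1 | intermediate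
36 | C5 primary alcohol | O=C1C[C@@H](CCO)[C@H](C/C(C)=C2\C[C@]3(C(=O)O[C@@H]4CC(C)=C([C@@H](C)CCCO[Si](CC)(CC)CC)[C@@H](O[Si](C)(C)C(C)(C)C)[C@@H]43)[C@@H](C(=C)OS(=O)(=O)C(F)(F)F)[C@H]2O[Si](CC)(CC)CC)O1 | intermediate
37 | C5 aldehyde | O=C1C[C@@H](CC=O)[C@H](C/C(C)=C2\C[C@]3(C(=O)O[C@@H]4CC(C)=C([C@@H](C)CCCO[Si](CC)(CC)CC)[C@@H](O[Si](C)(C)C(C)(C)C)[C@@H]43)[C@@H](C(=C)OS(=O)(=O)C(F)(F)F)[C@H]2O[Si](CC)(CC)CC)O1 | intermediate
38 | bridged ten-membered allylic alcohol, C4=C15H2 exocyclic, C5–OH epimers | C1C(=O)O[C@H]2C/C(C)=C4\C[C@]5(C(=O)O[C@@H]6CC(C)=C([C@@H](C)CCCO[Si](CC)(CC)CC)[C@@H](O[Si](C)(C)C(C)(C)C)[C@@H]65)[C@@H](C(=C)C(O)C[C@H]12)[C@H]4O[Si](CC)(CC)CC | intermediate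
39 | bridged ten-membered α-methylene ketone | C1C(=O)O[C@H]2C/C(C)=C4\C[C@]5(C(=O)O[C@@H]6CC(C)=C([C@@H](C)CCCO[Si](CC)(CC)CC)[C@@H](O[Si](C)(C)C(C)(C)C)[C@@H]65)[C@@H](C(=C)C(=O)C[C@H]12)[C@H]4O[Si](CC)(CC)CC | intermediate
40 | bridged ten-membered C5 vinyl triflate (key-step precursor) | C1C(=O)O[C@H]2C/C(C)=C4\C[C@]5(C(=O)O[C@@H]6CC(C)=C([C@@H](C)CCCO[Si](CC)(CC)CC)[C@@H](O[Si](C)(C)C(C)(C)C)[C@@H]65)[C@@H](/C(C)=C(\OS(=O)(=O)C(F)(F)F)C[C@H]12)[C@H]4O[Si](CC)(CC)CC | intermediate
41 | silyl-protected 13-nor dimer with C10 exocyclic methylene (key-step product) | C1C(=O)O[C@H]2CC(=C)[C@@]34C[C@]5(C(=O)O[C@@H]6CC(C)=C([C@@H](C)CCCO[Si](CC)(CC)CC)[C@@H](O[Si](C)(C)C(C)(C)C)[C@@H]65)[C@@H](C(C)=C3C[C@H]12)[C@H]4O[Si](CC)(CC)CC | intermediate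
42 | silyl-protected 13-nor dimer with C10 β-methyl | C1C(=O)O[C@H]2C[C@H](C)[C@@]34C[C@]5(C(=O)O[C@@H]6CC(C)=C([C@@H](C)CCCO[Si](CC)(CC)CC)[C@@H](O[Si](C)(C)C(C)(C)C)[C@@H]65)[C@@H](C(C)=C3C[C@H]12)[C@H]4O[Si](CC)(CC)CC | intermediate
43 | C11 dimethylaminomethyl lactone (Mannich base, C11 epimers) | CN(C)CC1C(=O)O[C@H]2C[C@H](C)[C@@]34C[C@]5(C(=O)O[C@@H]6CC(C)=C([C@@H](C)CCCO[Si](CC)(CC)CC)[C@@H](O[Si](C)(C)C(C)(C)C)[C@@H]65)[C@@H](C(C)=C3C[C@H]12)[C@H]4O[Si](CC)(CC)CC | intermediate (not isolated)
44 | C11 trimethylammoniomethyl lactone iodide | C[N+](C)(C)CC1C(=O)O[C@H]2C[C@H](C)[C@@]34C[C@]5(C(=O)O[C@@H]6CC(C)=C([C@@H](C)CCCO[Si](CC)(CC)CC)[C@@H](O[Si](C)(C)C(C)(C)C)[C@@H]65)[C@@H](C(C)=C3C[C@H]12)[C@H]4O[Si](CC)(CC)CC.[I-] | intermediate (not isolated)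
45 | α-methylene lactone with C2–OTES, C1′–OTES, C6′–OTBS | C=C1C(=O)O[C@H]2C[C@H](C)[C@@]34C[C@]5(C(=O)O[C@@H]6CC(C)=C([C@@H](C)CCCO[Si](CC)(CC)CC)[C@@H](O[Si](C)(C)C(C)(C)C)[C@@H]65)[C@@H](C(C)=C3C[C@H]12)[C@H]4O[Si](CC)(CC)CC | intermediate
46 | C2, C1′ diol with C6′–OTBS | C=C1C(=O)O[C@H]2C[C@H](C)[C@@]34C[C@]5(C(=O)O[C@@H]6CC(C)=C([C@@H](C)CCCO)[C@@H](O[Si](C)(C)C(C)(C)C)[C@@H]65)[C@@H](C(C)=C3C[C@H]12)[C@H]4O | intermediate
47 | C6′ tert-butyldimethylsilyl ether of the target (C2, C1′ diacetate) | C=C1C(=O)O[C@H]2C[C@H](C)[C@@]34C[C@]5(C(=O)O[C@@H]6CC(C)=C([C@@H](C)CCCOC(C)=O)[C@@H](O[Si](C)(C)C(C)(C)C)[C@@H]65)[C@@H](C(C)=C3C[C@H]12)[C@H]4OC(C)=O | intermediate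
48 | CNP0211028.3 | C=C1C(=O)O[C@H]2C[C@H](C)[C@@]34C[C@]5(C(=O)O[C@@H]6CC(C)=C([C@@H](C)CCCOC(C)=O)[C@@H](O)[C@@H]65)[C@@H](C(C)=C3C[C@H]12)[C@H]4OC(C)=O | target

## Step count and least certain steps

Total: 36 steps. Longest linear sequence: 31 steps (steps 1, 3–10 and 15–36, from 1 and 2). Steps 2 and 11–14 are the side branches.

**Step 31 (key step).** The most likely failure is slow carbopalladation of the tetrasubstituted bridgehead alkene, so that the vinylpalladium is lost by reduction or attacks C10 in the competing 6-exo mode. Fallback: a vinyl radical cyclisation, which does not need coordination of the hindered alkene. It sets out from 40, which is converted with Me3SnSnMe3, Pd(PPh3)4 and LiCl into the vinylstannane F1 and with iodine into the vinyl iodide F2. Bu3SnH/AIBN should then give 5-exo closure of the C5 radical onto C1, and the tertiary C10 radical takes hydrogen on the open face. The fallback comes back to the route at 42.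

**Step 7.** Ring closure may fail because both alkenes are 1,1-disubstituted and one is flanked by a silyloxy group and a branched chain, so catalyst decomposition or dimerisation can win. Fallback: ring closure on the unprotected allylic alcohol, where the hydroxyl is smaller and can assist the ruthenium carbene. It sets out from 10, which is desilylated (HF·pyridine) to the diene alcohol F3; metathesis gives the bicyclic alcohol F4, and silylation with TBSOTf returns to 11.

**Step 16.** The hindered tertiary enolate may alkylate on the wrong face (C11′ epimer) or simply transfer a proton to 24.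

**Step 19.** Methyl transfer may be too slow, giving reductive cyclisation without the methyl group or direct methyl addition to the aldehyde. Fallback: a stoichiometric titanium-mediated alkyne–aldehyde coupling followed by cross-coupling. It sets out from 28; Cp2Ti(PMe3)2 (divalent titanium) should give the oxatitanacycle, iodine cleaves it to the vinyl iodide F5, and Negishi methylation (MeZnCl, Pd(PPh3)4) returns to 29.

**Step 30.** The enone may react through the s-cis conformer in the ten-membered ring and give the enolate with oxygen trans to C3, from which the Heck closure is impossible. Fallback: triflation of the saturated ketone under thermodynamic control instead of kinetic enolate trapping. It sets out from 39, which is hydrogenated at the methylene (H2, RhCl(PPh3)3) to the ketone F6; Tf2O with 2,6-di-tert-butyl-4-methylpyridine should give the more substituted enol triflate and return to 40.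

**Step 32.** Hydrogen may be delivered to the wrong face of the C10 radical, giving the C10 epimer. Fallback: a carbonyl-directed hydrogenation in place of the radical process. It sets out from 41 and uses [Ir(cod)(PCy3)(py)]PF6 and H2 in CH2Cl2; the lactone oxygen at C8 lies on the face that must receive hydrogen and can bind the cationic iridium. It returns to 42 without a new intermediate.

Further compounds

F1 | step 31 | C5 trimethylstannyl analogue of 40 | C1C(=O)O[C@H]2C/C(C)=C4\C[C@]5(C(=O)O[C@@H]6CC(C)=C([C@@H](C)CCCO[Si](CC)(CC)CC)[C@@H](O[Si](C)(C)C(C)(C)C)[C@@H]65)[C@@H](/C(C)=C(\[Sn](C)(C)C)C[C@H]12)[C@H]4O[Si](CC)(CC)CC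
F2 | step 31 | C5 vinyl iodide analogue of 40 | C1C(=O)O[C@H]2C/C(C)=C4\C[C@]5(C(=O)O[C@@H]6CC(C)=C([C@@H](C)CCCO[Si](CC)(CC)CC)[C@@H](O[Si](C)(C)C(C)(C)C)[C@@H]65)[C@@H](/C(C)=C(\I)C[C@H]12)[C@H]4O[Si](CC)(CC)CC
F3 | step 7 | C6′ alcohol of lactone diene 10 | C1C(=O)O[C@H](CC(C)=C)[C@@H]1[C@H](O)C(=C)[C@@H](C)CCC=C(C)C
F4 | step 7 | C6′ alcohol of bicyclic lactone 11 | C1C(=O)O[C@@H]2CC(C)=C([C@@H](C)CCC=C(C)C)[C@@H](O)[C@@H]21
F5 | step 19 | C10 vinyl iodide analogue of 29 | O=C1C[C@@H](C=C)[C@H](C/C(I)=C2\C[C@]3(C(=O)O[C@@H]4CC(C)=C([C@@H](C)CCCO[Si](CC)(CC)CC)[C@@H](O[Si](C)(C)C(C)(C)C)[C@@H]43)[C@@H]([C@@H](C)OCc5ccc(OC)cc5)C2O)O1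
F6 | step 30 | bridged ten-membered C5 ketone with C4–H and C4 methyl (C4 epimers) | C1C(=O)O[C@H]2C/C(C)=C4\C[C@]5(C(=O)O[C@@H]6CC(C)=C([C@@H](C)CCCO[Si](CC)(CC)CC)[C@@H](O[Si](C)(C)C(C)(C)C)[C@@H]65)[C@@H](C(C)C(=O)C[C@H]12)[C@H]4O[Si](CC)(CC)CC
F0 | step 32 | none | none
A1 | alternative 1 | bromomethyl-butenolide enal, precursor of the zinc-mediated ring closure | O=C/C([C@@H](C)CCCOC(C)=O)=C(/C)C[C@H]1OC(=O)C(CBr)=C1
A2 | alternative 1 | seco-eudesmanolide monomer with free C6′ hydroxyl | C=C1C(=O)O[C@@H]2CC(C)=C([C@@H](C)CCCOC(C)=O)[C@@H](O)[C@@H]21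
A3 | alternative 2 | epoxide of the six–seven fused bicycle (epoxide across C1 and the future C13′) | C1C(=O)O[C@H]2C[C@H](C)[C@]34O[C@H]3[C@H](O[Si](CC)(CC)CC)[C@@H](O[Si](C)(C)C(C)(C)C)C(C)=C4C[C@H]12
A4 | alternative 2 | guaianolide half with quaternary C1 bearing the C13′ aldehyde | C1C(=O)O[C@H]2C[C@H](C)[C@]3(C=O)[C@H](O[Si](CC)(CC)CC)[C@@H](O[Si](C)(C)C(C)(C)C)C(C)=C3C[C@H]12
A5 | alternative 3 | C11 vinyl triflate with free trans C8 hydroxyl | O[C@H]2C[C@H](C)[C@@]34C[C@]5(C(=O)O[C@@H]6CC(C)=C([C@@H](C)CCCOC(C)=O)[C@@H](O[Si](C)(C)C(C)(C)C)[C@@H]65)[C@@H](C(C)=C3C[C@@H]2C(=C)OS(=O)(=O)C(F)(F)F)[C@H]4OC(C)=O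
A6 | alternative 3 | C6′ silyl ether of the target | C=C1C(=O)O[C@H]2C[C@H](C)[C@@]34C[C@]5(C(=O)O[C@@H]6CC(C)=C([C@@H](C)CCCOC(C)=O)[C@@H](O[Si](C)(C)C(C)(C)C)[C@@H]65)[C@@H](C(C)=C3C[C@H]12)[C@H]4OC(C)=O
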